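**Retrosynthetic overview**

- The target is reached by removing eleven benzyl ethers from a fully O-benzylated trimer; no skeletal bond is made after the key step.
- The strategy rests on ring C of each upper fisetinidol unit: the C2 aryl group, the C3 hydroxyl and the C4 bond to ring A of catechin (at C8 and at C6) are 2,3-trans-3,4-trans, so H at C4 and O at C3 are cis to each other and trans to the C2 aryl group. That is the outcome of a syn H/B addition across C3=C4 of a 4-arylflav-3-ene from the face away from the C2 aryl group, so both upper units come from one twofold hydroboration-oxidation.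
- The two interflavan bonds (C4 to C6 and C4 to C8) are made earlier as sp2-sp2 bonds, by a twofold Suzuki-Miyaura coupling of 6,8-dibromo-penta-O-benzylcatechin with an (S)-flav-3-en-4-yl boronate.
- The boronate comes from the enol triflate of an (S)-flavanone, made by rhodium-catalysed asymmetric 1,4-addition of an arylboronic acid to 7-benzyloxychromone.
- No ring is formed: rings A, B and C of catechin and the chromone bicycle are bought, ring B of each upper unit is attached by the conjugate addition, and the two upper heterocycles are saturated last.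

Key step: step 9

Assumption: the (1S,4S) antipode of the diene ligand is taken to give the (S)-flavanone, by analogy with the sense of induction on cyclic enones; a pilot run would confirm this, and the (1R,4R) ligand would be used instead if the sense is opposite.

**Route**

Step 1
Reactants: 1 (+)-catechin
Product: 2 5,7,3',4'-tetra-O-benzyl-(+)-catechin (3-OH free)
Conditions: BnBr (4.5 equiv), K2CO3 (5 equiv), DMF, 0 °C to rt, argon
Reagents that add atoms: benzyl bromide, BrCc1ccccc1
Why: Williamson ether synthesis in which K2CO3 deprotonates only the four phenols and leaves the secondary 3-OH free; exclusion of oxygen prevents catechol oxidation and base-induced C2 epimerisation, so both stereocentres of catechin are carried through.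

Step 2
Reactants: 2 5,7,3',4'-tetra-O-benzyl-(+)-catechin
Product: 3 3,5,7,3',4'-penta-O-benzyl-(+)-catechin
Conditions: NaH (1.5 equiv), BnBr (1.3 equiv), n-Bu4NI (cat.), DMF, 0 °C to rt
Reagents that add atoms: benzyl bromide, BrCc1ccccc1
Why: Williamson etherification of the secondary alkoxide; with no free phenol left the pyran ring cannot open, so C2 and C3 are not at risk.

Step 3
Reactants: 3 3,5,7,3',4'-penta-O-benzyl-(+)-catechin
Product: 4 6,8-dibromo-3,5,7,3',4'-penta-O-benzyl-(+)-catechin
Conditions: NBS (2.1 equiv), CH2Cl2, −20 °C to rt, dark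
Reagents that add atoms: N-bromosuccinimide, O=C1CCC(=O)N1Br
Why: Electrophilic aromatic bromination at C8 and C6, the only free positions of ring A and each activated by two ortho oxygens and one para oxygen, so both should react before the less electron-rich ring B does.

Step 4
Reactants: 5 7-hydroxychromone
Product: 6 7-benzyloxychromone
Conditions: BnBr (1.2 equiv), K2CO3 (1.5 equiv), acetone, reflux
Reagents that add atoms: benzyl bromide, BrCc1ccccc1
Why: Williamson ether synthesis on the acidic 7-OH; carbonate in acetone is too weak a nucleophile to open the pyranone ring.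

Step 5
Reactants: 6 7-benzyloxychromone; 7 3,4-bis(benzyloxy)phenylboronic acid
Product: 8 (S)-7,3',4'-tris(benzyloxy)flavanone
Conditions: [RhCl(C2H4)2]2 (2.5 mol%), (1S,4S)-2,5-diphenylbicyclo[2.2.2]octa-2,5-diene (5.5 mol%), 7 (2.5 equiv), K3PO4 (0.5 equiv), toluene/H2O 10:1, 40 °C
Reagents that add atoms: none
Why: Hayashi-Miyaura asymmetric 1,4-addition in which the aryl group passes from boron to monovalent rhodium, the chromone C2=C3 bond inserts enantioface-selectively within the chiral diene pocket and the oxa-π-allyl rhodium species is protonated, setting C2 as S (the spatial arrangement of (2R)-fisetinidol); the weak base and low temperature limit retro-oxa-Michael racemisation.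

Step 6
Reactants: 8 (S)-7,3',4'-tris(benzyloxy)flavanone
Product: 10 (S)-7,3',4'-tris(benzyloxy)flav-3-en-4-yl trifluoromethanesulfonate, via lithium enolate 9 (not isolated)
Conditions: LiN(SiMe3)2 (1.15 equiv) added to 8 and PhNTf2 (1.3 equiv), THF/DMPU 10:1, −78 °C, then to −40 °C; cold aq. NH4Cl quench
Reagents that add atoms: N-phenylbis(trifluoromethanesulfonimide), O=S(=O)(N(c1ccccc1)S(=O)(=O)C(F)(F)F)C(F)(F)F
Why: Kinetic deprotonation at C3 gives the enolate, which is O-sulfonylated by the triflimide already present (enol triflate formation); at low temperature this trapping should outrun E1cB expulsion of the C2–O1 phenoxide, so C2 stays S.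

Step 7
Reactants: 10 (S)-7,3',4'-tris(benzyloxy)flav-3-en-4-yl trifluoromethanesulfonate
Product: 11 (S)-7,3',4'-tris(benzyloxy)flav-3-en-4-yl pinacol boronate
Conditions: B2pin2 (1.2 equiv), PdCl2(dppf) (3 mol%), dppf (3 mol%), KOPh (1.5 equiv), toluene, 50 °C, dark
Reagents that add atoms: bis(pinacolato)diboron, CC1(C)OB(OC1(C)C)B1OC(C)(C)C(C)(C)O1
Why: Miyaura borylation: oxidative addition of the alkenyl C–OTf bond to zerovalent palladium (formed from the divalent precatalyst), phenoxide-assisted transmetallation with the diboron and reductive elimination; KOPh is too weak a base to drive homocoupling, and C2 is not involved.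

Step 8
Reactants: 4 6,8-dibromo-3,5,7,3',4'-penta-O-benzyl-(+)-catechin; 11 (S)-7,3',4'-tris(benzyloxy)flav-3-en-4-yl pinacol boronate
Product: 12 6,8-bis[(2S)-7,3',4'-tris(benzyloxy)flav-3-en-4-yl]-3,5,7,3',4'-penta-O-benzylcatechin
Conditions: 11 (2.6 equiv), Pd(OAc)2 (10 mol%), SPhos (20 mol%), K3PO4 (6 equiv), degassed toluene/H2O 10:1, 70 °C, dark
Reagents that add atoms: none
Why: Twofold Suzuki-Miyaura coupling; the bulky electron-rich biarylphosphine supports oxidative addition of zerovalent palladium into the di-ortho-oxygenated C6–Br and C8–Br bonds and transmetallation of the hindered alkenyl boronate, and the excess of 11 covers protodeboronation; no stereocentre is formed or touched.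

Step 9
Reactants: 12 6,8-bis[(2S)-7,3',4'-tris(benzyloxy)flav-3-en-4-yl]-3,5,7,3',4'-penta-O-benzylcatechin
Product: 14 undeca-O-benzyl fisetinidol-(4α→8)-catechin-(6→4α)-fisetinidol (free 3-OH on both upper units), via twofold C3-borane adduct 13 (not isolated)
Conditions: BH3·THF (8 equiv), THF, 0 °C to rt; then 3 M aq. NaOH, 30% H2O2, 0 °C to rt
Reagents that add atoms: hydrogen peroxide, OO (gives the C3 oxygen); borane as its THF complex, B (gives boron in 13 and the C4 hydrogen)
Why: Proposed new method: BH3 adds across C3=C4 of each flavene unit through a concerted four-centre syn transition state with boron at C3 and hydride at C4, and alkaline peroxide then turns each C3–B bond into C3–O with retention; the closest known reactions are hydroboration-oxidation of flav-3-enes to 2,3-trans-flavan-3-ols and of 4-aryl-2H-chromenes to trans-4-arylchroman-3-ols, whereas the twofold reaction on a 6,8-bis(flav-3-en-4-yl)catechin is untested. No ring is closed; the two heterocycles are only saturated. C3 of each upper unit is controlled by the neighbouring C2 aryl group, which blocks one face of the half-chair so that boron enters trans to it, and C4 is controlled by the syn delivery of hydride on that same face, which places ring A of catechin cis to the C2 aryl group (2,3-trans-3,4-trans, C4 S). The step needs C3 regioselectivity and anti facial selectivity in both units: the first should follow from C3 being the less substituted carbon and the one made electron-rich through C4a by the para 7-benzyloxy group and the ortho ring oxygen, the second from the stereocentre next to the carbon that takes boron, so neither depends on the catechin core or on the rotamer about the C4–aryl bond. Benzyl ethers and the cyclic benzylic C2–O1 bonds are inert to borane and alkaline peroxide, and inside the ring the C3–B and C2–O1 bonds cannot become syn-periplanar, so thermal B–O elimination is not expected.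

Step 10
Reactants: 14 undeca-O-benzyl fisetinidol-(4α→8)-catechin-(6→4α)-fisetinidol
Product: 15 fisetinidol-(4α→8)-catechin-(6→4α)-fisetinidol
Conditions: H2 (1 atm), Pd(OH)2 on carbon (20 wt%), THF/MeOH/H2O 20:10:1, rt; filtration under argon, Sephadex LH-20, lyophilisation
Reagents that add atoms: none
Why: Heterogeneous hydrogenolysis of the eleven O-benzyl bonds; under neutral conditions at one atmosphere the diarylmethine C4–C bonds and the cyclic C2–O1 ethers should be cleaved far more slowly, so all eight stereocentres are kept.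

**Compound list**

1 | (+)-catechin, (2R,3S) | Oc1cc(O)c2c(c1)O[C@H](c1ccc(O)c(O)c1)[C@@H](O)C2 | starting material
2 | 5,7,3',4'-tetra-O-benzyl-(+)-catechin | c1ccccc1COc1cc(OCc3ccccc3)c2c(c1)O[C@H](c1ccc(OCc3ccccc3)c(OCc3ccccc3)c1)[C@@H](O)C2 | intermediate
3 | 3,5,7,3',4'-penta-O-benzyl-(+)-catechin | c1ccccc1COc1cc(OCc3ccccc3)c2c(c1)O[C@H](c1ccc(OCc3ccccc3)c(OCc3ccccc3)c1)[C@@H](OCc1ccccc1)C2 | intermediate
4 | 6,8-dibromo-3,5,7,3',4'-penta-O-benzyl-(+)-catechin | c1ccccc1COc1c(Br)c(OCc3ccccc3)c2c(c1Br)O[C@H](c1ccc(OCc3ccccc3)c(OCc3ccccc3)c1)[C@@H](OCc1ccccc1)C2 | intermediate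
5 | 7-hydroxychromone | O=c1ccoc2cc(O)ccc12 | starting material
6 | 7-benzyloxychromone | O=c1ccoc2cc(OCc3ccccc3)ccc12 | intermediate
7 | 3,4-bis(benzyloxy)phenylboronic acid | OB(O)c1ccc(OCc2ccccc2)c(OCc2ccccc2)c1 | starting material
8 | (S)-7,3',4'-tris(benzyloxy)flavanone | c1ccccc1COc1ccc2c(c1)O[C@H](c1ccc(OCc3ccccc3)c(OCc3ccccc3)c1)CC2=O | intermediate
9 | lithium enolate of 8 (C3=C4–OLi, C2 S) | c1ccccc1COc1ccc2c(c1)O[C@H](c1ccc(OCc3ccccc3)c(OCc3ccccc3)c1)C=C2O[Li] | intermediate
10 | (S)-7,3',4'-tris(benzyloxy)flav-3-en-4-yl trifluoromethanesulfonate | c1ccccc1COc1ccc2c(c1)O[C@H](c1ccc(OCc3ccccc3)c(OCc3ccccc3)c1)C=C2OS(=O)(=O)C(F)(F)F | intermediate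
11 | (S)-7,3',4'-tris(benzyloxy)flav-3-en-4-yl pinacol boronate | c1ccccc1COc1ccc2c(c1)O[C@H](c1ccc(OCc3ccccc3)c(OCc3ccccc3)c1)C=C2B1OC(C)(C)C(C)(C)O1 | intermediate
12 | 6,8-bis[(2S)-7,3',4'-tris(benzyloxy)flav-3-en-4-yl]-3,5,7,3',4'-penta-O-benzylcatechin | c7ccccc7COc1c(C3=C[C@@H](c4ccc(OCc7ccccc7)c(OCc7ccccc7)c4)Oc4cc(OCc7ccccc7)ccc43)c(OCc7ccccc7)c2c(c1C1=C[C@@H](c3ccc(OCc7ccccc7)c(OCc7ccccc7)c3)Oc3cc(OCc7ccccc7)ccc31)O[C@H](c1ccc(OCc7ccccc7)c(OCc7ccccc7)c1)[C@@H](OCc7ccccc7)C2 | intermediate
13 | twofold C3-borane adduct of 12 (BH2 at C3 of each upper unit, 2,3-trans-3,4-trans) | c7ccccc7COc1c([C@@H]3c4ccc(OCc7ccccc7)cc4O[C@H](c4ccc(OCc7ccccc7)c(OCc7ccccc7)c4)[C@H]3B)c(OCc7ccccc7)c2c(c1[C@@H]1c3ccc(OCc7ccccc7)cc3O[C@H](c3ccc(OCc7ccccc7)c(OCc7ccccc7)c3)[C@H]1B)O[C@H](c1ccc(OCc7ccccc7)c(OCc7ccccc7)c1)[C@@H](OCc7ccccc7)C2 | intermediate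
14 | undeca-O-benzyl fisetinidol-(4α→8)-catechin-(6→4α)-fisetinidol (upper units 2R,3S,4S with free 3-OH; central unit 2R,3S) | c7ccccc7COc1c([C@@H]3c4ccc(OCc7ccccc7)cc4O[C@H](c4ccc(OCc7ccccc7)c(OCc7ccccc7)c4)[C@H]3O)c(OCc7ccccc7)c2c(c1[C@@H]1c3ccc(OCc7ccccc7)cc3O[C@H](c3ccc(OCc7ccccc7)c(OCc7ccccc7)c3)[C@H]1O)O[C@H](c1ccc(OCc7ccccc7)c(OCc7ccccc7)c1)[C@@H](OCc7ccccc7)C2 | intermediate
15 | fisetinidol-(4α→8)-catechin-(6→4α)-fisetinidol | Oc1ccc2c(c1)O[C@H](c1ccc(O)c(O)c1)[C@@H](O)[C@@H]2c1c(O)c2c(c([C@@H]3c4ccc(O)cc4O[C@H](c4ccc(O)c(O)c4)[C@H]3O)c1O)O[C@H](c1ccc(O)c(O)c1)[C@@H](O)C2 | target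

**Step count**

Total: 10 steps. Longest linear sequence: 7 steps (steps 4 to 10, from 7-hydroxychromone 5).

**Steps most likely to fail**

1. Step 9 (twofold hydroboration-oxidation). Borane may add slowly to the two trisubstituted alkenes flanked by the ortho benzyloxy groups of ring A, facial selectivity may be incomplete in one unit, or boron may go partly to C4. The fallback is the known capture of a C4 cation and sets out from triflate 10 and penta-O-benzylcatechin 3. Palladium-catalysed formate reduction of 10 (Pd(OAc)2, PPh3, HCO2H, Et3N, DMF, 60 °C) should give (S)-7,3',4'-tris(benzyloxy)flav-3-ene F1. Catalytic dihydroxylation (K2OsO4·2H2O, N-methylmorpholine N-oxide, acetone/H2O) from the face away from the C2 aryl group should give (2R,3S,4S)-7,3',4'-tris(benzyloxy)flavan-3,4-diol F2, the 2,3-trans-3,4-cis diol. Ionisation of the 4-OH of F2 (2.5 equiv) with Me3SiOTf in CH2Cl2 at −40 °C in the presence of 3 gives a C4 benzylic cation stabilised by the 7-benzyloxy group and the ring oxygen. Capture by C8 and then C6 of ring A, mainly trans to the C3 oxygen, should lead to 14, where the route is rejoined; minor 4β isomers would be removed by chromatography.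

2. Step 8 (twofold Suzuki-Miyaura coupling). The coupling may stall after the first C–C bond because the second C–Br bond is more hindered, while the alkenyl boronate is lost to protodeboronation and the bromide to hydrodebromination. The fallback reverses the roles of the partners and sets out from dibromide 4 and triflate 10. Twofold bromine-lithium exchange on 4 (t-BuLi, 4.2 equiv, THF, −78 °C) should give 6,8-dilithio-penta-O-benzylcatechin F3. Transmetallation with ZnCl2 gives the 6,8-bis(chlorozinc) reagent F4. Negishi coupling of F4 with 10 (2.4 equiv; Pd(OAc)2, SPhos, THF, 50 °C) moves oxidative addition to the unhindered alkenyl triflate and should give 12, where the route is rejoined.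

3. Step 6 (enol triflate formation). If O-sulfonylation is slow, the enolate may expel the C2–O1 phenoxide and open to the chalcone, which loses material and erodes the C2 configuration. The fallback avoids the enolate, the triflate and the boronate and sets out from flavanone 8 and dibromide 4. Condensation of 8 with p-toluenesulfonyl hydrazide (EtOH, 60 °C) should give (S)-7,3',4'-tris(benzyloxy)flavanone N-tosylhydrazone F5. A twofold Barluenga coupling of F5 (2.6 equiv) with 4 (Pd2(dba)3 as zerovalent palladium source, XPhos, LiOtBu, dioxane, 90 °C) proceeds by palladium carbene formation, aryl migration to C4 and β-hydride elimination of a C3 hydrogen. It should give 12 directly, where the route is rejoined.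

**Further compounds**

F1 | step 9 | (S)-7,3',4'-tris(benzyloxy)flav-3-ene | c1ccccc1COc1ccc2c(c1)O[C@H](c1ccc(OCc3ccccc3)c(OCc3ccccc3)c1)C=C2
F2 | step 9 | (2R,3S,4S)-7,3',4'-tris(benzyloxy)flavan-3,4-diol (2,3-trans-3,4-cis) | c1ccccc1COc1ccc2c(c1)O[C@H](c1ccc(OCc3ccccc3)c(OCc3ccccc3)c1)[C@@H](O)[C@H]2O
F3 | step 8 | 6,8-dilithio-3,5,7,3',4'-penta-O-benzylcatechin | c1ccccc1COc1c([Li])c(OCc3ccccc3)c2c(c1[Li])O[C@H](c1ccc(OCc3ccccc3)c(OCc3ccccc3)c1)[C@@H](OCc1ccccc1)C2
F4 | step 8 | 6,8-bis(chlorozinc)-3,5,7,3',4'-penta-O-benzylcatechin | c1ccccc1COc1c([Zn]Cl)c(OCc3ccccc3)c2c(c1[Zn]Cl)O[C@H](c1ccc(OCc3ccccc3)c(OCc3ccccc3)c1)[C@@H](OCc1ccccc1)C2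
F5 | step 6 | (S)-7,3',4'-tris(benzyloxy)flavanone N-tosylhydrazone (C=N geometry not specified) | c1ccccc1COc1ccc2c(c1)O[C@H](c1ccc(OCc3ccccc3)c(OCc3ccccc3)c1)CC2=NNS(=O)(=O)c1ccc(C)cc1
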